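**Retrosynthetic overview**
1. Schisandrone ⇐ benzyl ether 14 (hydrogenolysis). The C4–aryl bond ⇐ Friedel–Crafts addition of veratrole to the C4 benzylic cation of hydroxytetralone 12, anti to the cis-2,3-dimethyl face.
2. The cyclohexanone ring (the only ring made; C1–C8a bond) ⇐ Parham cyclisation of bromo amide 11. The C4–C4a bond ⇐ aryl Grignard addition to aldehyde 7, followed by ring bromination.
3. Aldehyde 7 ⇐ ozonolysis of γ,δ-unsaturated amide 6.
4. Key step: the C2–C3 bond and both methyl stereocentres ⇐ Eschenmoser–Claisen [3,3] rearrangement of (R,E)-pent-3-en-2-ol 4 with 1,3-chirality transfer; 4 ⇐ (R)-but-3-yn-2-ol 1, the only source of chirality.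
5. Ring order: both arenes are bought; the carbocycle is closed in step 7 and C4 is set last, on the ring.

Assumption: compounds 1, 2, 5, 8, 10 and 13 are purchased; 5 (N,N-dimethylpropionamide dimethyl acetal) is taken as a catalogue reagent.

**Step 1**
Reactants: 1, (R)-but-3-yn-2-ol; 2, iodomethane
Product: 3, (R)-pent-3-yn-2-ol
Conditions: n-BuLi (2.1 equiv), THF, −78 → −20 °C; MeI (1.05 equiv), DMPU, −78 °C → rt
Reagents that add atoms: iodomethane (2), CI
Why: Acetylide alkylation of the O,C-dianion; the acetylide carbon is far more nucleophilic than the lithium alkoxide, so methylation is at carbon and the carbinol stereocentre is untouched.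

**Step 2**
Reactants: 3, (R)-pent-3-yn-2-ol
Product: 4, (R,E)-pent-3-en-2-ol
Conditions: Red-Al, THF, 0 °C → rt; aq. Rochelle salt; careful distillation (volatile)
Reagents that add atoms: none
Why: Hydroxyl-directed trans-hydroalumination of a propargylic alcohol gives only the E-allylic alcohol and does not touch the stereocentre.

**Step 3 (key step)**
Reactants: 4, (R,E)-pent-3-en-2-ol; 5, 1,1-dimethoxy-N,N-dimethylpropan-1-amine
Product: 6, (2S,3S,4E)-N,N,2,3-tetramethylhex-4-enamide
Conditions: 5 (2 equiv), xylenes, 140 °C, sealed tube, 16 h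
Reagents that add atoms: 5, CCC(OC)(OC)N(C)C (supplies the CH3CH–C(NMe2) unit; two MeOH are lost)
Why: Eschenmoser–Claisen rearrangement; the ketene N,O-acetal has its C-methyl cis to oxygen (A1,3 strain with NMe2), and a chair transition state with the carbinol methyl equatorial forms the C2–C3 bond suprafacially, so the (R)-carbinol is relayed into the anti (2S,3S) pair and an E-propenyl group. The minor syn isomer and the few percent of Z-alkene leakage are removed at the crystalline stages 11/14.

**Step 4**
Reactants: 6
Product: 7, (2S,3R)-N,N,2,3-tetramethyl-4-oxobutanamide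
Conditions: O3, CH2Cl2, −78 °C; Me2S, −78 °C → rt; used crude and cold
Reagents that add atoms: ozone, [O-][O+]=O
Why: Ozonolysis removes the propenyl terminus (as acetaldehyde) to unmask C4 as an aldehyde; the tertiary amide is inert and the neutral reductive work-up avoids epimerising the α-stereocentre.

**Step 5**
Reactants: 7; 8, 1-(benzyloxy)-4-bromo-2-methoxybenzene
Product: 9, (2S,3R,4RS)-4-[4-(benzyloxy)-3-methoxyphenyl]-4-hydroxy-N,N,2,3-tetramethylbutanamide (both C4 epimers)
Conditions: 8, Mg, THF (ArMgBr, 1.3 equiv); add to 7, THF, −78 → −20 °C; sat. NH4Cl (neutral work-up)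
Reagents that add atoms: 8, COc1cc(Br)ccc1OCc1ccccc1 (aryl group; Br is lost)
Why: Grignard 1,2-addition is chemoselective for the aldehyde over the tertiary amide at low temperature and forms the C4–C4a bond; the carbinol configuration is irrelevant because C4 is ionised in step 8.

**Step 6**
Reactants: 9; 10, N-bromosuccinimide
Product: 11, (2S,3R,4RS)-4-[4-(benzyloxy)-2-bromo-5-methoxyphenyl]-4-hydroxy-N,N,2,3-tetramethylbutanamide
Conditions: NBS (1.05 equiv), MeCN, 0 °C, dark
Reagents that add atoms: NBS (10), O=C1CCC(=O)N1Br
Why: Electrophilic aromatic bromination goes to the only ring position para to an alkoxy group (para to OMe, ortho to the side chain), as in veratryl systems; this is the future C8a.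

**Step 7**
Reactants: 11
Product: 12, (2S,3R,4RS)-7-(benzyloxy)-4-hydroxy-6-methoxy-2,3-dimethyl-3,4-dihydronaphthalen-1(2H)-one
Conditions: MeLi (1.05 equiv), then t-BuLi (2.1 equiv), THF, −78 → −20 °C; sat. NH4Cl
Reagents that add atoms: none
Why: Parham cyclisation; Br/Li exchange and 6-exo attack of the aryllithium on the dimethylamide close the ring regiospecifically at the former C–Br carbon, and the ketone is released only on quench, so C2 is never exposed to base as a ketone.

**Step 8**
Reactants: 12; 13, 1,2-dimethoxybenzene (veratrole)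
Product: 14, (2S,3S,4R)-7-(benzyloxy)-4-(3,4-dimethoxyphenyl)-6-methoxy-2,3-dimethyl-3,4-dihydronaphthalen-1(2H)-one
Conditions: veratrole (10 equiv), FeCl3 (10 mol%), CH2Cl2, 0 °C → rt
Reagents that add atoms: 13, COc1ccccc1OC
Why: Friedel–Crafts alkylation; both C4 epimers ionise to the same para-benzyloxy-stabilised cation, and veratrole (para to one OMe) attacks the face opposite the cis-2,3-dimethyl groups, giving the 3,4-trans (4R) product.

**Step 9**
Reactants: 14
Product: 15, schisandrone
Conditions: H2 (1 atm), 10% Pd/C, EtOAc, rt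
Reagents that add atoms: none
Why: Hydrogenolysis of the benzyl aryl ether under neutral conditions leaves the epimerisable C2, the electron-rich aryl ketone and the diarylmethine intact.

**Compound list**
1 | (R)-but-3-yn-2-ol | C[C@@H](O)C#C | starting material
2 | iodomethane | CI | starting material
3 | (R)-pent-3-yn-2-ol | C[C@@H](O)C#CC | intermediate
4 | (R,E)-pent-3-en-2-ol | C[C@@H](O)/C=C/C | intermediate
5 | 1,1-dimethoxy-N,N-dimethylpropan-1-amine | CCC(OC)(OC)N(C)C | starting material
6 | (2S,3S,4E)-N,N,2,3-tetramethylhex-4-enamide | CN(C)C(=O)[C@@H](C)[C@@H](C)/C=C/C | intermediate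
7 | (2S,3R)-N,N,2,3-tetramethyl-4-oxobutanamide | CN(C)C(=O)[C@@H](C)[C@@H](C)C=O | intermediate
8 | 1-(benzyloxy)-4-bromo-2-methoxybenzene | COc1cc(Br)ccc1OCc1ccccc1 | starting material
9 | (2S,3R,4RS)-4-[4-(benzyloxy)-3-methoxyphenyl]-4-hydroxy-N,N,2,3-tetramethylbutanamide | CN(C)C(=O)[C@@H](C)[C@@H](C)C(O)c1ccc(OCc2ccccc2)c(OC)c1 | intermediate
10 | N-bromosuccinimide | O=C1CCC(=O)N1Br | starting material
11 | (2S,3R,4RS)-4-[4-(benzyloxy)-2-bromo-5-methoxyphenyl]-4-hydroxy-N,N,2,3-tetramethylbutanamide | CN(C)C(=O)[C@@H](C)[C@@H](C)C(O)c1cc(OC)c(OCc2ccccc2)cc1Br | intermediate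
12 | (2S,3R,4RS)-7-(benzyloxy)-4-hydroxy-6-methoxy-2,3-dimethyl-3,4-dihydronaphthalen-1(2H)-one | COc1cc2c(cc1OCc1ccccc1)C(=O)[C@@H](C)[C@@H](C)C2O | intermediate
13 | 1,2-dimethoxybenzene (veratrole) | COc1ccccc1OC | starting material
14 | (2S,3S,4R)-7-(benzyloxy)-4-(3,4-dimethoxyphenyl)-6-methoxy-2,3-dimethyl-3,4-dihydronaphthalen-1(2H)-one | COc1cc2c(cc1OCc1ccccc1)C(=O)[C@@H](C)[C@@H](C)[C@@H]2c1ccc(OC)c(OC)c1 | intermediate
15 | schisandrone, (2S,3S,4R)-4-(3,4-dimethoxyphenyl)-7-hydroxy-6-methoxy-2,3-dimethyl-3,4-dihydronaphthalen-1(2H)-one | COc1cc2c(cc1O)C(=O)[C@@H](C)[C@@H](C)[C@@H]2c1ccc(OC)c(OC)c1 | target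

**Total step count:** 9
**Longest linear sequence:** 9 (fully linear from 1)

**Steps most likely to fail, with fallbacks**
1. Step 8 (arylation of the tetralone cation). The cation can lose H3 and aromatise to a 1-naphthol, and Lewis acid could erode C2. Fallback: reverse the order. Arylate the open-chain bromo carbinol 11 with veratrole first; the cation is held reversibly by the amide oxygen and cannot aromatise, and A1,3 strain should direct attack anti to the CH(Me)CONMe2 branch, which gives the same C4 configuration. Then close the ring by Parham cyclisation of the resulting diaryl bromo amide.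
2. Step 7 (Parham closure on a hydroxy amide). The aryllithium may be quenched by internal proton transfer, or 11 may lactonise before use. Fallback: close the ring electrophilically instead. Deoxygenate C4 of 9 (Et3SiH/TFA, no bromination), cyclise the amide by Tf2O/2-chloropyridine activation (acylation can only occur para to OMe), then install the veratryl group at C4 after debenzylation by DDQ oxidation to the para-quinone methide and acid-mediated addition of veratrole.
3. Step 6 (NBS on the electron-rich benzylic carbinol). Ipso attack, alcohol oxidation or lactonisation could compete. Fallback: bring the halogen in on the arene. Para-iodinate 5-bromo-2-methoxyphenol (NIS) and benzylate it to 1-(benzyloxy)-5-bromo-4-iodo-2-methoxybenzene; selective I/Mg exchange (i-PrMgCl·LiCl, −40 °C) and addition to 7 gives 11 directly.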